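The numbers belong to no real substance; the run is a simulation.

Start with the early hours of the flask, when the first portion of X meets G and L together.

    X + G ⇌ X.G (K1 = 26 L mol⁻¹, k1 = 15000 L mol⁻¹ min⁻¹)
    X.G ⇌ G + Z (K2 = 0.024 M, k2 = 68 min⁻¹)
    X + L → X.L (k3 = 0.31 L mol⁻¹ min⁻¹)

X 10 mM (in portions, 3); L 1.00 mM; G 0.99 µM; time 15 d; the portions of X follow each other after 6.0 h, the first at the start

- the reaction counts as stopped when no species that holds the X changes by six tenths of a point or more over the second half of the time
- run time (flask): 15 d

- why nothing more happens at 15 d, or that something still does (forward and back rates have come level / all of X has reacted / it is still moving / no working catalyst is left)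
- how much Z there is at 15 d, in percent of the X charged
- amount of Z if the flask were left three thousand times as long, in percent of the X charged

Apply the bench rule for a catalyst: G carries X and Z to their equilibrium, whose ratio Z/X is the product of the two equilibrium constants, 0.624. That gives Z a share of 38.4% of X and Z together. The charge of G is 0.00990% of the X, so drop X.G from the balance.

Now compare rates per X at the start. Bound X falls back 8.48 times as often as it goes on to Z, so the net constant of G's route, with G taken as free, is 0.00157 min⁻¹. L's route has 3.10 × 10⁻⁴ min⁻¹, so G leads by a factor of 5.05.

Then follow the drift, and find where the rule stops working. G's net rate sinks to zero as Z/X nears equilibrium, while L keeps taking X with no way back. L is the limiting reagent, at 10.0% of the X charged. At the equilibrium split of what L leaves, 55.4% of the charge stands as X, and with X held there L has a half-life of 0.280 d. The time after the last portion is 51.8 such half-lives, so count L's whole charge as X.L.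

Multiply the fraction L leaves by Z's share to get 34.6%, the equilibrium share of the remainder.

The forecast gives forward and back rates have come level, 34.6% and 34.6%, and adds that “no further change follows however long it is left”. The simulation gives forward and back rates have come level, 34.6% and 34.6%. At 15.0 d this flask holds X 55.4%, Z 34.6% and X.L 10.0% of the X charged, with L at 0% of its charge.

Reckon the neighbouring flask the same way, with 2.5 mM of X and the other charges unchanged. There L amounts to 40.0% of the X charged. Standing X then gives L a half-life of 1.68 d, and the run lasts 8.92 of them. The equilibrium share of the remainder comes to 23.1%. The neighbouring flask ends with X 37.0%, X.L 39.9% and L at 0.13% of its charge, and with Z at 23.1%.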